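**Plan**
Retrosynthesis: the esters come off first (C8 angelate; C2/C9 acetates back to PMB ethers). Then the ring bond C7–C8 is cut: C13=C11–C7–C8–OH is a homoallylic alcohol whose allyl part lies inside the lactone, so the α-methylene-γ-butyrolactone fused at C6/C7 is the allyl-transposed adduct of a C6-substituted α-(bromomethyl)butenolide (C13–Br, C11=C7) and a C8 aldehyde on the same chain.
Further cuts: C7=C11 (RCM) and O6–C12 (ester); C4–CH3 and C5–C6 (alkyne C4≡C5 plus acrolein); C9–C10 (alkenyl iodide plus glyceraldehyde acetonide); C1=C10 (iodo-Wittig); C3–C4 (acetylide plus glycidyl ether).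
Forward: chain C1–C5, then the Z-iodoalkene, C8–C10, C6/C7, the butenolide (first ring), the ten-membered carbocycle (last ring), the angelate, and finally the acetates.
Stereochemistry: C2 is bought (glycidyl ether); C9 is relayed from a sacrificial glyceraldehyde carbon (Felkin–Anh); C6 is set by ProPhenol catalysis; C7 and C8 are both relayed from C6 in the ring closure (trans-lactone, chair, chelation by O9). 4E comes from trans-hydroalumination/iodination/methyl coupling, 1(10)Z from the iodo-ylide, and the angelate Z is bought.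

Key step: step 14

Remark: germacrane numbering (ring C1–C10, lactone C11–C13, C14 on C10, C15 on C4) is used for all intermediates; the CIP letters at C6 (S in 11–16, R from 17 on) and at C7 (R in 21, S in 23–25) change only because neighbouring groups change priority, not because the centres change in space.

Step 1
Reactants: 1 (R)-trityl glycidyl ether
Product: 2 (R)-1-(trityloxy)pent-4-yn-2-ol
Conditions: LiC≡CH·ethylenediamine, DMSO, 0 °C → rt; aq NH4Cl
Reagents that add atoms: lithium acetylide ethylenediamine complex ([Li+].[C-]#C.NCCN)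
Why: Acetylide opening of the epoxide (SN2 at the terminal carbon C3) leaves the bought C2 stereocentre untouched and delivers C4 and C5.

Step 2
Reactants: 2 (R)-1-(trityloxy)pent-4-yn-2-ol
Product: 3 (R)-4-(4-methoxybenzyloxy)-5-(trityloxy)pent-1-yne
Conditions: NaH, PMBCl, TBAI (cat.), THF/DMF, 0 °C → rt
Reagents that add atoms: 4-methoxybenzyl chloride (COc1ccc(CCl)cc1)
Why: Williamson etherification puts on O2 a group that should survive every later step and leave oxidatively at the end together with its O9 counterpart.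

Step 3
Reactants: 3 (R)-4-(4-methoxybenzyloxy)-5-(trityloxy)pent-1-yne
Product: 4 (R)-2-(4-methoxybenzyloxy)pent-4-yn-1-ol
Conditions: TsOH·H2O (cat.), MeOH/CH2Cl2, rt
Reagents that add atoms: none
Why: Acid-catalysed SN1 solvolysis of the trityl ether (cation trapped by methanol) frees the primary alcohol while the PMB ether and the alkyne are inert to catalytic acid.

Step 4
Reactants: 4 (R)-2-(4-methoxybenzyloxy)pent-4-yn-1-ol
Product: 5 (R)-2-(4-methoxybenzyloxy)pent-4-ynal
Conditions: Dess–Martin periodinane, NaHCO3, CH2Cl2, 0 °C → rt; used crude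
Reagents that add atoms: none
Why: Buffered Dess–Martin oxidation should give the α-alkoxy aldehyde without epimerising C2.

Step 5
Reactants: 5 (R)-2-(4-methoxybenzyloxy)pent-4-ynal
Product: 6 (4R,2Z)-2-iodo-4-(4-methoxybenzyloxy)hept-2-en-6-yne
Conditions: EtPPh3I, n-BuLi, THF, rt; I2, −78 °C; NaHMDS, −20 °C; then 5, −78 → −20 °C
Reagents that add atoms: ethyltriphenylphosphonium iodide (CC[P+](c1ccccc1)(c1ccccc1)c1ccccc1.[I-]); iodine (II)
Why: The Stork–Zhao-type Wittig olefination with the α-iodoethylidene ylide is Z-selective (kinetic cis-oxaphosphetane, iodine cis to the chain), which installs C10, the C14 methyl and the future 1(10)Z geometry in one step.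

Step 6
Reactants: 6 (4R,2Z)-2-iodo-4-(4-methoxybenzyloxy)hept-2-en-6-yne; 7 (S)-2,2-dimethyl-1,3-dioxolane-4-carbaldehyde
Product: 8 (1R,4R,2Z)-1-[(4S)-2,2-dimethyl-1,3-dioxolan-4-yl]-2-methyl-4-(4-methoxybenzyloxy)hept-2-en-6-yn-1-ol
Conditions: CrCl2 (5 equiv), NiCl2 (2 mol %), DMSO, rt; 7 in excess
Reagents that add atoms: none
Why: The Nozaki–Hiyama–Kishi alkenyl–aldehyde coupling forms C9–C10 with retention of the Z geometry, and Felkin–Anh addition anti to the dioxolane C–O bond should set C9, the dioxolane carbon being a sacrificial control element that is cut away in step 13.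

Step 7
Reactants: 8 (1R,4R,2Z)-1-[(4S)-2,2-dimethyl-1,3-dioxolan-4-yl]-2-methyl-4-(4-methoxybenzyloxy)hept-2-en-6-yn-1-ol
Product: 9 (4S)-4-[(1R,4R,2Z)-1,4-bis(4-methoxybenzyloxy)-2-methylhept-2-en-6-yn-1-yl]-2,2-dimethyl-1,3-dioxolane
Conditions: NaH, PMBCl, TBAI (cat.), THF/DMF, 0 °C → rt
Reagents that add atoms: 4-methoxybenzyl chloride (COc1ccc(CCl)cc1)
Why: Williamson etherification places on O9 the benzylic ether that is meant to chelate the metal in the key step (a silyl ether would not).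

Step 8
Reactants: 9 (4S)-4-[(1R,4R,2Z)-1,4-bis(4-methoxybenzyloxy)-2-methylhept-2-en-6-yn-1-yl]-2,2-dimethyl-1,3-dioxolane; 10 acrolein
Product: 11 (3S,7R,10R,8Z)-10-[(4S)-2,2-dimethyl-1,3-dioxolan-4-yl]-7,10-bis(4-methoxybenzyloxy)-9-methyldeca-1,8-dien-4-yn-3-ol
Conditions: ProPhenol (20 mol %; the antipode that gives 6S, to be fixed on a model alkyne), Ph3P=O (40 mol %), Me2Zn (3 equiv), toluene, 0 °C; aq NH4Cl
Reagents that add atoms: none
Why: The zinc–ProPhenol catalysed asymmetric alkynylation of an enal adds the zinc acetylide to one face of acrolein under catalyst control, so C6 is set independently of the remote C2 and C9 centres.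

Step 9
Reactants: 11 (3S,7R,10R,8Z)-10-[(4S)-2,2-dimethyl-1,3-dioxolan-4-yl]-7,10-bis(4-methoxybenzyloxy)-9-methyldeca-1,8-dien-4-yn-3-ol
Product: 13 (3S,7R,10R,4Z,8Z)-10-[(4S)-2,2-dimethyl-1,3-dioxolan-4-yl]-5-iodo-7,10-bis(4-methoxybenzyloxy)-9-methyldeca-1,4,8-trien-3-ol, via cyclic alkenylalanate 12 (not isolated)
Conditions: Red-Al, THF, 0 °C → rt; EtOAc; I2, −78 °C; aq Rochelle salt
Reagents that add atoms: iodine (II)
Why: Hydroxyl-directed trans-hydroalumination of the propargylic alcohol places aluminium on C4 in a five-membered alkoxyalanate, and iodinolysis with retention gives the (Z)-γ-iodo allylic alcohol with iodine cis to C6.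

Step 10
Reactants: 13 (3S,7R,10R,4Z,8Z)-10-[(4S)-2,2-dimethyl-1,3-dioxolan-4-yl]-5-iodo-7,10-bis(4-methoxybenzyloxy)-9-methyldeca-1,4,8-trien-3-ol
Product: 14 (3S,7R,10R,4E,8Z)-10-[(4S)-2,2-dimethyl-1,3-dioxolan-4-yl]-7,10-bis(4-methoxybenzyloxy)-5,9-dimethyldeca-1,4,8-trien-3-ol
Conditions: Me2CuLi (5 equiv), Et2O, 0 °C
Reagents that add atoms: lithium dimethylcuprate ([Li+].C[Cu-]C)
Why: Cuprate cross-coupling of the alkenyl iodide proceeds with retention, so the C15 methyl ends cis to C6 and the C4=C5 alkene is E.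

Step 11
Reactants: 14 (3S,7R,10R,4E,8Z)-10-[(4S)-2,2-dimethyl-1,3-dioxolan-4-yl]-7,10-bis(4-methoxybenzyloxy)-5,9-dimethyldeca-1,4,8-trien-3-ol; 15 2-(bromomethyl)acrylic acid
Product: 16 the O6 2-(bromomethyl)acrylate ester of 14
Conditions: DCC, DMAP (5 mol %), CH2Cl2, −20 → 0 °C
Reagents that add atoms: none
Why: Steglich esterification at low temperature acylates the only free hydroxyl (O6) and, with only catalytic DMAP, should leave the allylic bromide of the acid intact.

Step 12
Reactants: 16 the O6 2-(bromomethyl)acrylate ester of 14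
Product: 17 (5R)-3-(bromomethyl)-5-[(1E,4R,5Z,7R)-7-[(4S)-2,2-dimethyl-1,3-dioxolan-4-yl]-4,7-bis(4-methoxybenzyloxy)-2,6-dimethylhepta-1,5-dienyl]furan-2(5H)-one
Conditions: Grubbs II (10 mol %), CH2Cl2 (5 mM), 40 °C
Reagents that add atoms: none
Why: Ring-closing metathesis initiates at the only monosubstituted alkene (C7) and closes the five-membered butenolide onto the acrylate (C7=C11) with loss of ethylene, the trisubstituted C4=C5 and C1=C10 alkenes being too hindered to compete.

Step 13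
Reactants: 17 (5R)-3-(bromomethyl)-5-[(1E,4R,5Z,7R)-7-[(4S)-2,2-dimethyl-1,3-dioxolan-4-yl]-4,7-bis(4-methoxybenzyloxy)-2,6-dimethylhepta-1,5-dienyl]furan-2(5H)-one
Product: 19 (2R,5R,3Z,7E)-8-[(2R)-4-(bromomethyl)-5-oxo-2,5-dihydrofuran-2-yl]-2,5-bis(4-methoxybenzyloxy)-3,7-dimethylocta-3,7-dienal, via terminal diol 18 (not isolated)
Conditions: H5IO6, EtOAc, 0 °C; used at once
Reagents that add atoms: none
Why: Periodic acid hydrolyses the terminal acetonide and cleaves the resulting 1,2-diol in one flask (glycol cleavage), which unveils the C8 aldehyde without base and removes the sacrificial stereocentre.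

Step 14
Reactants: 19 (2R,5R,3Z,7E)-8-[(2R)-4-(bromomethyl)-5-oxo-2,5-dihydrofuran-2-yl]-2,5-bis(4-methoxybenzyloxy)-3,7-dimethylocta-3,7-dienal
Product: 21 (2R,6R,7R,8R,9R,1(10)Z,4E)-8-hydroxy-2,9-bis(4-methoxybenzyloxy)germacra-1(10),4,11(13)-trien-12,6-olide, via allylindium dibromide 20 (not isolated)
Conditions: In powder (3 equiv), DMF/THF, syringe-pump addition of 19 (final 2 mM), rt; aq NH4Cl
Reagents that add atoms: none
Why: Proposed new method: indium inserts into the allylic C13–Br bond and the allylindium adds through C7 (SE2', allyl transposition) to the tethered C8 aldehyde, which forms C7–C8, moves the alkene to C11=C13 (the α-methylene lactone) and leaves O8 free. The closest known reactions are the intermolecular Zn/In Barbier allylation of aldehydes with γ-substituted α-(bromomethyl)butenolides and the metal-mediated ring-closing allylations of ω-formyl 2-(bromomethyl)acrylates that close ten-membered germacranolide rings; the ring-closing use of a butenolide-embedded allyl unit is the untested part. Only the ten-membered carbocycle C1–C10 is closed, by 10-exo-trig attack on the aldehyde through a six-membered chair (In–O–C8–C7–C11–C13), the lactone being already in place. C7 is set by C6: a ten-membered ring can only span the flat five-membered ring with the C5–C6 and C7–C8 bonds on opposite faces, so C8 should enter anti to C5 (trans-lactone), the same face that steric control chooses intermolecularly; C8 is set by the chair, in which the ring locks C6 trans to C13 (an E-crotyl-type reagent) and C9 sits equatorial, giving the 7,8-anti alcohol, and In(III) chelation between the aldehyde oxygen and the O9 PMB ether (8,9-syn) is the matched case. The step needs γ (C7) over α (C13) attack, which the cyclic transition state and the 12-membered ring required for α-attack should secure, and ring closure over oligomerisation, which slow addition at high dilution and the turn imposed by the 1(10)Z alkene should secure; the neutral conditions spare the base-labile doubly allylic C6–H and the epimerisable α-alkoxy aldehyde.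

Step 15
Reactants: 21 (2R,6R,7R,8R,9R,1(10)Z,4E)-8-hydroxy-2,9-bis(4-methoxybenzyloxy)germacra-1(10),4,11(13)-trien-12,6-olide; 22 angelic acid
Product: 23 (2R,6R,7S,8R,9R,1(10)Z,4E)-8-angeloyloxy-2,9-bis(4-methoxybenzyloxy)germacra-1(10),4,11(13)-trien-12,6-olide
Conditions: 22, 2,4,6-trichlorobenzoyl chloride, Et3N, toluene, rt; then 21, 70 °C
Reagents that add atoms: none
Why: Yamaguchi-type mixed-anhydride esterification without DMAP is the established way to angeloylate a hindered secondary alcohol without Z→E isomerisation to the tiglate.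

Step 16
Reactants: 23 (2R,6R,7S,8R,9R,1(10)Z,4E)-8-angeloyloxy-2,9-bis(4-methoxybenzyloxy)germacra-1(10),4,11(13)-trien-12,6-olide
Product: 24 (2R,6R,7S,8R,9R,1(10)Z,4E)-8-angeloyloxy-2,9-dihydroxygermacra-1(10),4,11(13)-trien-12,6-olide
Conditions: DDQ, CH2Cl2/pH 7 buffer, 0 °C
Reagents that add atoms: none
Why: Oxidative PMB cleavage by DDQ (benzylic hydride abstraction, then hydrolysis of the oxocarbenium ions) under buffered conditions should free O2 and O9 and leave the esters, the lactone and the alkenes intact.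

Step 17
Reactants: 24 (2R,6R,7S,8R,9R,1(10)Z,4E)-8-angeloyloxy-2,9-dihydroxygermacra-1(10),4,11(13)-trien-12,6-olide
Product: 25 (2R,6R,7S,8R,9R,1(10)Z,4E)-2,9-diacetoxy-8-angeloyloxygermacra-1(10),4,11(13)-trien-12,6-olide (CNP0499619.1)
Conditions: Ac2O, pyridine, DMAP (cat.), CH2Cl2, 0 °C → rt
Reagents that add atoms: acetic anhydride (CC(=O)OC(C)=O)
Why: DMAP-catalysed acetylation of the two secondary allylic alcohols should be fast enough to outrun 1,2-migration of the angeloyl group.

**Compound list**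
1 | (R)-trityl glycidyl ether | C1O[C@H]1COC(c1ccccc1)(c1ccccc1)c1ccccc1 | starting material
2 | (R)-1-(trityloxy)pent-4-yn-2-ol | C#CC[C@@H](O)COC(c1ccccc1)(c1ccccc1)c1ccccc1 | intermediate
3 | (R)-4-(4-methoxybenzyloxy)-5-(trityloxy)pent-1-yne | C#CC[C@@H](OCc1ccc(OC)cc1)COC(c1ccccc1)(c1ccccc1)c1ccccc1 | intermediate
4 | (R)-2-(4-methoxybenzyloxy)pent-4-yn-1-ol | C#CC[C@@H](OCc1ccc(OC)cc1)CO | intermediate
5 | (R)-2-(4-methoxybenzyloxy)pent-4-ynal | C#CC[C@@H](OCc1ccc(OC)cc1)C=O | intermediate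
6 | (4R,2Z)-2-iodo-4-(4-methoxybenzyloxy)hept-2-en-6-yne | C#CC[C@@H](OCc1ccc(OC)cc1)/C=C(/C)I | intermediate
7 | (S)-2,2-dimethyl-1,3-dioxolane-4-carbaldehyde ((S)-glyceraldehyde acetonide) | O=C[C@@H]1COC(C)(C)O1 | starting material
8 | (1R,4R,2Z)-1-[(4S)-2,2-dimethyl-1,3-dioxolan-4-yl]-2-methyl-4-(4-methoxybenzyloxy)hept-2-en-6-yn-1-ol | C#CC[C@@H](OCc1ccc(OC)cc1)/C=C(/C)[C@@H](O)[C@@H]1COC(C)(C)O1 | intermediate
9 | (4S)-4-[(1R,4R,2Z)-1,4-bis(4-methoxybenzyloxy)-2-methylhept-2-en-6-yn-1-yl]-2,2-dimethyl-1,3-dioxolane | C#CC[C@@H](OCc1ccc(OC)cc1)/C=C(/C)[C@@H](OCc1ccc(OC)cc1)[C@@H]1COC(C)(C)O1 | intermediate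
10 | acrolein | C=CC=O | starting material
11 | (3S,7R,10R,8Z)-10-[(4S)-2,2-dimethyl-1,3-dioxolan-4-yl]-7,10-bis(4-methoxybenzyloxy)-9-methyldeca-1,8-dien-4-yn-3-ol | C=C[C@H](O)C#CC[C@@H](OCc1ccc(OC)cc1)/C=C(/C)[C@@H](OCc1ccc(OC)cc1)[C@@H]1COC(C)(C)O1 | intermediate
12 | sodium cyclic alkenylalanate of 11 (O6–Al–C4 five-membered ring, two 2-methoxyethoxy groups on Al) | [Na+].C=C[C@@H]1O[Al-](OCCOC)(OCCOC)C(=C1)C[C@@H](OCc1ccc(OC)cc1)/C=C(/C)[C@@H](OCc1ccc(OC)cc1)[C@@H]1COC(C)(C)O1 | intermediate (not isolated)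
13 | (3S,7R,10R,4Z,8Z)-10-[(4S)-2,2-dimethyl-1,3-dioxolan-4-yl]-5-iodo-7,10-bis(4-methoxybenzyloxy)-9-methyldeca-1,4,8-trien-3-ol | C=C[C@H](O)/C=C(\I)C[C@@H](OCc1ccc(OC)cc1)/C=C(/C)[C@@H](OCc1ccc(OC)cc1)[C@@H]1COC(C)(C)O1 | intermediate
14 | (3S,7R,10R,4E,8Z)-10-[(4S)-2,2-dimethyl-1,3-dioxolan-4-yl]-7,10-bis(4-methoxybenzyloxy)-5,9-dimethyldeca-1,4,8-trien-3-ol | C=C[C@H](O)/C=C(\C)C[C@@H](OCc1ccc(OC)cc1)/C=C(/C)[C@@H](OCc1ccc(OC)cc1)[C@@H]1COC(C)(C)O1 | intermediate
15 | 2-(bromomethyl)acrylic acid | C=C(CBr)C(=O)O | starting material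
16 | O6 2-(bromomethyl)acrylate ester of 14 | C=C[C@H](OC(=O)C(=C)CBr)/C=C(\C)C[C@@H](OCc1ccc(OC)cc1)/C=C(/C)[C@@H](OCc1ccc(OC)cc1)[C@@H]1COC(C)(C)O1 | intermediate
17 | (5R)-3-(bromomethyl)-5-[(1E,4R,5Z,7R)-7-[(4S)-2,2-dimethyl-1,3-dioxolan-4-yl]-4,7-bis(4-methoxybenzyloxy)-2,6-dimethylhepta-1,5-dienyl]furan-2(5H)-one | O=C1O[C@@H](C=C1CBr)/C=C(\C)C[C@@H](OCc1ccc(OC)cc1)/C=C(/C)[C@@H](OCc1ccc(OC)cc1)[C@@H]1COC(C)(C)O1 | intermediate
18 | terminal 1,2-diol from hydrolysis of the acetonide of 17 | O=C1O[C@@H](C=C1CBr)/C=C(\C)C[C@@H](OCc1ccc(OC)cc1)/C=C(/C)[C@@H](OCc1ccc(OC)cc1)[C@@H](O)CO | intermediate (not isolated)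
19 | (2R,5R,3Z,7E)-8-[(2R)-4-(bromomethyl)-5-oxo-2,5-dihydrofuran-2-yl]-2,5-bis(4-methoxybenzyloxy)-3,7-dimethylocta-3,7-dienal | O=C1O[C@@H](C=C1CBr)/C=C(\C)C[C@@H](OCc1ccc(OC)cc1)/C=C(/C)[C@@H](OCc1ccc(OC)cc1)C=O | intermediate
20 | allylindium dibromide from 19 (In on C13; drawn as the dibromide component of the sesquihalide) | O=C1O[C@@H](C=C1C[In](Br)Br)/C=C(\C)C[C@@H](OCc1ccc(OC)cc1)/C=C(/C)[C@@H](OCc1ccc(OC)cc1)C=O | intermediate (not isolated)
21 | (2R,6R,7R,8R,9R,1(10)Z,4E)-8-hydroxy-2,9-bis(4-methoxybenzyloxy)germacra-1(10),4,11(13)-trien-12,6-olide | C=C1C(=O)O[C@@H]2/C=C(\C)C[C@@H](OCc3ccc(OC)cc3)/C=C(/C)[C@@H](OCc3ccc(OC)cc3)[C@H](O)[C@@H]12 | intermediate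
22 | angelic acid ((Z)-2-methylbut-2-enoic acid) | C/C=C(/C)C(=O)O | starting material
23 | (2R,6R,7S,8R,9R,1(10)Z,4E)-8-angeloyloxy-2,9-bis(4-methoxybenzyloxy)germacra-1(10),4,11(13)-trien-12,6-olide | C=C1C(=O)O[C@@H]2/C=C(\C)C[C@@H](OCc3ccc(OC)cc3)/C=C(/C)[C@@H](OCc3ccc(OC)cc3)[C@H](OC(=O)/C(C)=C\C)[C@@H]12 | intermediate
24 | (2R,6R,7S,8R,9R,1(10)Z,4E)-8-angeloyloxy-2,9-dihydroxygermacra-1(10),4,11(13)-trien-12,6-olide | C=C1C(=O)O[C@@H]2/C=C(\C)C[C@@H](O)/C=C(/C)[C@@H](O)[C@H](OC(=O)/C(C)=C\C)[C@@H]12 | intermediate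
25 | (2R,6R,7S,8R,9R,1(10)Z,4E)-2,9-diacetoxy-8-angeloyloxygermacra-1(10),4,11(13)-trien-12,6-olide | C=C1C(=O)O[C@@H]2/C=C(\C)C[C@@H](OC(C)=O)/C=C(/C)[C@@H](OC(C)=O)[C@H](OC(=O)/C(C)=C\C)[C@@H]12 | target

**Totals**
Total step count: 17.
Longest linear sequence: 17 steps (1 → 25); compounds 7, 10, 15 and 22 enter as bought reagents.

**Steps most likely to fail**

1. Step 14 (Proposed new method). The allylindium may be protonated or may oligomerise before the slow ten-membered ring closure, or it may add to the wrong aldehyde face if chair and chelation control diverge. The fallback uses two known reactions, an intermolecular Barbier allylation with a γ-substituted bromomethylbutenolide and a ring-closing metathesis to the ten-membered ring; it sets out from 5 (and 7) and comes back at 21. Wittig methylenation of 5 (Ph3P=CH2) should give (R)-3-(4-methoxybenzyloxy)hex-1-en-5-yne F1. The chemistry of steps 8–12 is then repeated on it: alkynylation of acrolein gives the enynol F2; Red-Al gives the cyclic alkenylalanate F3, which iodine turns into the iodo dienol F4; Me2CuLi gives the E-methyl dienol F5; esterification with 15 gives the bromomethylacrylate F6; and RCM gives the C1-vinyl bromomethylbutenolide F7. In parallel, isopropenylmagnesium bromide adds to 7 (Felkin–Anh) to give the isopropenyl carbinol F8, which is converted into its PMB ether F9 and cleaved with periodic acid through the diol F10 to (R)-2-(4-methoxybenzyloxy)-3-methylbut-3-enal F11. Indium-mediated Barbier allylation of F11 with F7 should give the open-chain methylene lactone F12 (trans-lactone, 7,8-anti, 8,9-syn). Ring-closing metathesis of F12 (Grubbs II, high dilution) between the C1 vinyl and the C10 isopropenyl group should close the ring as the strain-preferred 1(10)Z alkene, which is 21.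

2. Step 6. Facial selectivity in the addition to the α-alkoxy aldehyde may be poor (C9 epimers), and some Z/E erosion of the alkenylchromium is possible. The fallback sets out from the C9-epimer mixture of 8 and comes back at 8. Dess–Martin oxidation gives the Z-enone F13, and 1,2-reduction with Zn(BH4)2 (Et2O, −30 °C), in which zinc bridges the ketone and the adjacent dioxolane oxygen, should return the anti alcohol 8 by chelation control.

3. Step 15. Acylation of the hindered 8-hydroxyl may be slow, with isomerisation of the angeloyl unit to tigloyl or base-induced translactonisation to the 8,12-olide. The fallback builds the Z-alkene on the ester instead of transferring it; it sets out from 21 and comes back at 23. Steglich esterification of 21 with 2-[bis(2,2,2-trifluoroethoxy)phosphoryl]propanoic acid gives the phosphonopropionate ester F14, and Still–Gennari olefination with acetaldehyde (KHMDS, 18-crown-6, THF, −78 °C) should give the Z-2-methylbut-2-enoate 23.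

**Further compounds**
F1 | step 14 | (R)-3-(4-methoxybenzyloxy)hex-1-en-5-yne | C#CC[C@@H](OCc1ccc(OC)cc1)C=C
F2 | step 14 | enynol from F1 and acrolein (6S) | C=C[C@H](O)C#CC[C@@H](OCc1ccc(OC)cc1)C=C
F3 | step 14 | sodium cyclic alkenylalanate of F2 | [Na+].C=C[C@@H]1O[Al-](OCCOC)(OCCOC)C(=C1)C[C@@H](OCc1ccc(OC)cc1)C=C
F4 | step 14 | (Z)-iodo dienol from F3 | C=C[C@H](O)/C=C(\I)C[C@@H](OCc1ccc(OC)cc1)C=C
F5 | step 14 | (E)-methyl dienol from F4 | C=C[C@H](O)/C=C(\C)C[C@@H](OCc1ccc(OC)cc1)C=C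
F6 | step 14 | O6 2-(bromomethyl)acrylate of F5 | C=C[C@H](OC(=O)C(=C)CBr)/C=C(\C)C[C@@H](OCc1ccc(OC)cc1)C=C
F7 | step 14 | C1-vinyl 3-(bromomethyl)butenolide | O=C1O[C@@H](C=C1CBr)/C=C(\C)C[C@@H](OCc1ccc(OC)cc1)C=C
F8 | step 14 | (R)-1-[(4S)-2,2-dimethyl-1,3-dioxolan-4-yl]-2-methylprop-2-en-1-ol | C=C(C)[C@@H](O)[C@@H]1COC(C)(C)O1
F9 | step 14 | PMB ether of F8 | C=C(C)[C@@H](OCc1ccc(OC)cc1)[C@@H]1COC(C)(C)O1
F10 | step 14 | diol from hydrolysis of F9 | C=C(C)[C@@H](OCc1ccc(OC)cc1)[C@@H](O)CO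
F11 | step 14 | (R)-2-(4-methoxybenzyloxy)-3-methylbut-3-enal | C=C(C)[C@@H](OCc1ccc(OC)cc1)C=O
F12 | step 14 | open-chain Barbier adduct (α-methylene lactone with C1 vinyl and C10 isopropenyl groups) | C=C1C(=O)O[C@H](/C=C(\C)C[C@@H](OCc2ccc(OC)cc2)C=C)[C@H]1[C@@H](O)[C@H](OCc2ccc(OC)cc2)C(C)=C
F13 | step 6 | (4R,2Z)-1-[(4S)-2,2-dimethyl-1,3-dioxolan-4-yl]-2-methyl-4-(4-methoxybenzyloxy)hept-2-en-6-yn-1-one | C#CC[C@@H](OCc1ccc(OC)cc1)/C=C(/C)C(=O)[C@@H]1COC(C)(C)O1
F14 | step 15 | 8-O-{2-[bis(2,2,2-trifluoroethoxy)phosphoryl]propanoyl} ester of 21 | C=C1C(=O)O[C@@H]2/C=C(\C)C[C@@H](OCc3ccc(OC)cc3)/C=C(/C)[C@@H](OCc3ccc(OC)cc3)[C@H](OC(=O)C(C)P(=O)(OCC(F)(F)F)OCC(F)(F)F)[C@@H]12
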